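**Strategy.** The pyran ring is not closed directly. It is carved out of a seven-membered 2-aryl-2,3,4,5-tetrahydro-1,4-benzoxazepine, in which the O1–C2 aryl ether stereocentre is already in place, by deleting the ring nitrogen. The key step excises N4 as N2 and joins its two neighbours, which become C3 and C4 of the chroman. It exploits that C4 is benzylic to ring A (C4a), so the 1,1-diazene gives a short-lived C3/C4 biradical that recloses to the six-membered ring without touching C2. The stereocentre comes from an asymmetric Henry reaction. All three phenols and C-prenyl groups are released last by a protecting-group-free triple Claisen rearrangement.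

Key step: step 7

Remark: flavan numbering (O1, C2, C3, C4, C4a, C5–C8, C8a; ring B primed) is used for the chromans. The carbonate of step 1 is taken as a purchasable reagent (otherwise one operation from 2-methylbut-3-en-2-ol and Boc2O). Amine 4 is assumed to be brought to single-enantiomer quality, if needed, by crystallisation of a salt.

Step 1
Reactants: 1 3,4-dihydroxybenzaldehyde
Product: 2 3,4-bis[(2-methylbut-3-en-2-yl)oxy]benzaldehyde
Conditions: tert-butyl 2-methylbut-3-en-2-yl carbonate (2.5 equiv), Pd(PPh3)4 (2 mol %), THF, 0 °C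
Reagents that add atoms: tert-butyl 2-methylbut-3-en-2-yl carbonate, C=CC(C)(C)OC(=O)OC(C)(C)C
Why: Tsuji–Trost O-allylation: the Pd π-(1,1-dimethylallyl) complex formed by decarboxylative ionisation of the tertiary carbonate is attacked by phenoxide at its more substituted terminus under kinetic control at 0 °C, giving the branched aryl ether at both catechol oxygens.

Step 2
Reactants: 2 3,4-bis[(2-methylbut-3-en-2-yl)oxy]benzaldehyde
Product: 3 (R)-1-{3,4-bis[(2-methylbut-3-en-2-yl)oxy]phenyl}-2-nitroethan-1-ol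
Conditions: MeNO2 (10 equiv), Cu(OAc)2·H2O (5 mol %), indane-fused bis(oxazoline) ligand (enantiomer that gives the R adduct), EtOH, rt
Reagents that add atoms: nitromethane, C[N+](=O)[O-]
Why: Cu(II)–bis(oxazoline)-catalysed asymmetric Henry (nitroaldol) reaction; the chiral Lewis acid binds the aldehyde and delivers the nitronate to one face, which sets the carbinol centre (the later C2) as R.

Step 3
Reactants: 3 (R)-1-{3,4-bis[(2-methylbut-3-en-2-yl)oxy]phenyl}-2-nitroethan-1-ol
Product: 4 (R)-2-amino-1-{3,4-bis[(2-methylbut-3-en-2-yl)oxy]phenyl}ethan-1-ol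
Conditions: LiAlH4, THF, 0 °C to rt
Reagents that add atoms: none
Why: Hydride reduction of the aliphatic nitro group to the primary amine, which leaves the carbinol centre, the isolated alkenes and the aryl allyl ethers untouched.

Step 4
Reactants: 5 2-bromo-4-hydroxybenzaldehyde
Product: 6 2-bromo-4-[(3-methylbut-2-en-1-yl)oxy]benzaldehyde
Conditions: prenyl bromide, K2CO3, DMF, rt
Reagents that add atoms: prenyl bromide (1-bromo-3-methylbut-2-ene), CC(C)=CCBr
Why: Williamson ether synthesis: SN2 alkylation of the phenoxide, the only acidic site, by the primary allylic bromide.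

Step 5
Reactants: 4 (R)-2-amino-1-{3,4-bis[(2-methylbut-3-en-2-yl)oxy]phenyl}ethan-1-ol; 6 2-bromo-4-[(3-methylbut-2-en-1-yl)oxy]benzaldehyde
Product: 8 (R)-2-({2-bromo-4-[(3-methylbut-2-en-1-yl)oxy]benzyl}amino)-1-{3,4-bis[(2-methylbut-3-en-2-yl)oxy]phenyl}ethan-1-ol, via aldimine 7 (not isolated)
Conditions: MeOH, 3 Å MS, rt; then NaBH4, 0 °C
Reagents that add atoms: none
Why: Reductive amination: condensation to the aldimine and borohydride reduction give the secondary amine, while the aryl bromide, the ethers and the stereocentre are unaffected.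

Step 6
Reactants: 8 (R)-2-({2-bromo-4-[(3-methylbut-2-en-1-yl)oxy]benzyl}amino)-1-{3,4-bis[(2-methylbut-3-en-2-yl)oxy]phenyl}ethan-1-ol
Product: 9 (R)-2-{3,4-bis[(2-methylbut-3-en-2-yl)oxy]phenyl}-8-[(3-methylbut-2-en-1-yl)oxy]-2,3,4,5-tetrahydro-1,4-benzoxazepine
Conditions: CuI (10 mol %), 3,4,7,8-tetramethyl-1,10-phenanthroline (20 mol %), Cs2CO3, toluene, 80 °C, Ar
Reagents that add atoms: none
Why: Ullmann-type copper-catalysed intramolecular C–O coupling of the aryl bromide with the secondary alkoxide closes the seven-membered ring; the carbinol C–O bond is never broken, so the configuration is retained, N-arylation would need a four-membered ring, and 80 °C should stay below the range in which the tertiary allyl aryl ethers rearrange at a useful rate.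

Step 7
Reactants: 9 (R)-2-{3,4-bis[(2-methylbut-3-en-2-yl)oxy]phenyl}-8-[(3-methylbut-2-en-1-yl)oxy]-2,3,4,5-tetrahydro-1,4-benzoxazepine
Product: 12 (S)-2-{3,4-bis[(2-methylbut-3-en-2-yl)oxy]phenyl}-7-[(3-methylbut-2-en-1-yl)oxy]chromane, via N-amino amide adduct 10 (not isolated), via 1,1-diazene 11 (not isolated)
Conditions: N-(benzyloxy)-N-(pivaloyloxy)-4-(trifluoromethyl)benzamide (1.5 equiv), THF, 45 °C
Reagents that add atoms: none
Why: The secondary amine is aminated at nitrogen by the anomeric amide with loss of pivalate to give 10, which expels benzyl 4-(trifluoromethyl)benzoate by a HERON-type reductive elimination to give the 1,1-diazene 11; 11 loses N2 to a C3/C4 biradical (C4 benzylic to ring A) that collapses by radical–radical coupling. The closest known reaction type is the nitrogen deletion (deaminative ring contraction) of benzylic secondary amines with anomeric amides, as in tetrahydroisoquinoline to indane. The six-membered pyran ring is closed by intramolecular recombination of the tethered biradical, a 7→6 ring contraction in which the new C3–C4 σ bond replaces the C3–N–C4 bridge. No new stereocentre is formed: C2 is not a radical centre and keeps the configuration fixed in steps 2 and 6, and its descriptor changes from R to S only because C3 loses its nitrogen. The step needs C–C recombination to outrun β-scission of the C2–O1 bond (to a styrene and an ortho-quinone methide), 1,2-hydrogen shift to a hydrazone and tetrazene formation; the benzylic stabilisation at C4, the short tether that holds both radical centres in one molecule and the mild temperature favour recombination.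

Step 8
Reactants: 12 (S)-2-{3,4-bis[(2-methylbut-3-en-2-yl)oxy]phenyl}-7-[(3-methylbut-2-en-1-yl)oxy]chromane
Product: 14 (S)-4-[7-hydroxy-6-(2-methylbut-3-en-2-yl)chroman-2-yl]-3,6-bis(3-methylbut-2-en-1-yl)benzene-1,2-diol, via ring-B-rearranged catechol 13 (not isolated)
Conditions: PhNEt2, Ar, sealed tube, 120 °C then 195 °C
Reagents that add atoms: none
Why: Three aromatic Claisen ([3,3]) rearrangements: at 120 °C each 1,1-dimethylallyl ether of ring B shifts to its only free ortho position (C2′ and C5′) to give the prenyl groups, and at 195 °C the 7-O-prenyl ether shifts with allyl inversion to C6, which should be preferred over C8 because C8 is flanked by O1 and O7; C2 is not involved.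

**Compound list**

1 | 3,4-dihydroxybenzaldehyde | O=Cc1ccc(O)c(O)c1 | starting material
2 | 3,4-bis[(2-methylbut-3-en-2-yl)oxy]benzaldehyde | O=Cc1ccc(OC(C)(C)C=C)c(OC(C)(C)C=C)c1 | intermediate
3 | (R)-1-{3,4-bis[(2-methylbut-3-en-2-yl)oxy]phenyl}-2-nitroethan-1-ol | [O-][N+](=O)C[C@H](O)c1ccc(OC(C)(C)C=C)c(OC(C)(C)C=C)c1 | intermediate
4 | (R)-2-amino-1-{3,4-bis[(2-methylbut-3-en-2-yl)oxy]phenyl}ethan-1-ol | NC[C@H](O)c1ccc(OC(C)(C)C=C)c(OC(C)(C)C=C)c1 | intermediate
5 | 2-bromo-4-hydroxybenzaldehyde | O=Cc1ccc(O)cc1Br | starting material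
6 | 2-bromo-4-[(3-methylbut-2-en-1-yl)oxy]benzaldehyde | O=Cc1ccc(OCC=C(C)C)cc1Br | intermediate
7 | (R)-2-[(E)-{2-bromo-4-[(3-methylbut-2-en-1-yl)oxy]benzylidene}amino]-1-{3,4-bis[(2-methylbut-3-en-2-yl)oxy]phenyl}ethan-1-ol (aldimine, not isolated) | O[C@@H](C/N=C/c1ccc(OCC=C(C)C)cc1Br)c1ccc(OC(C)(C)C=C)c(OC(C)(C)C=C)c1 | intermediate
8 | (R)-2-({2-bromo-4-[(3-methylbut-2-en-1-yl)oxy]benzyl}amino)-1-{3,4-bis[(2-methylbut-3-en-2-yl)oxy]phenyl}ethan-1-ol | O[C@@H](CNCc1ccc(OCC=C(C)C)cc1Br)c1ccc(OC(C)(C)C=C)c(OC(C)(C)C=C)c1 | intermediate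
9 | (R)-2-{3,4-bis[(2-methylbut-3-en-2-yl)oxy]phenyl}-8-[(3-methylbut-2-en-1-yl)oxy]-2,3,4,5-tetrahydro-1,4-benzoxazepine | N1C[C@@H](c2ccc(OC(C)(C)C=C)c(OC(C)(C)C=C)c2)Oc2cc(OCC=C(C)C)ccc2C1 | intermediate
10 | N-(benzyloxy)-N-[(2R)-2-{3,4-bis[(2-methylbut-3-en-2-yl)oxy]phenyl}-8-[(3-methylbut-2-en-1-yl)oxy]-2,3-dihydro-1,4-benzoxazepin-4(5H)-yl]-4-(trifluoromethyl)benzamide (not isolated) | O=C(c1ccc(cc1)C(F)(F)F)N(OCc1ccccc1)N1C[C@@H](c2ccc(OC(C)(C)C=C)c(OC(C)(C)C=C)c2)Oc2cc(OCC=C(C)C)ccc2C1 | intermediate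
11 | 1,1-diazene (isodiazene) of 9, with N4 bearing a terminal nitrogen (N4 positive, terminal N negative), 2R (not isolated) | [N-]=[N+]1C[C@@H](c2ccc(OC(C)(C)C=C)c(OC(C)(C)C=C)c2)Oc2cc(OCC=C(C)C)ccc2C1 | intermediate
12 | (S)-2-{3,4-bis[(2-methylbut-3-en-2-yl)oxy]phenyl}-7-[(3-methylbut-2-en-1-yl)oxy]chromane | C1C[C@@H](c2ccc(OC(C)(C)C=C)c(OC(C)(C)C=C)c2)Oc2cc(OCC=C(C)C)ccc21 | intermediate
13 | (S)-3,6-bis(3-methylbut-2-en-1-yl)-4-{7-[(3-methylbut-2-en-1-yl)oxy]chroman-2-yl}benzene-1,2-diol (not isolated) | C1C[C@@H](c2cc(CC=C(C)C)c(O)c(O)c2CC=C(C)C)Oc2cc(OCC=C(C)C)ccc21 | intermediate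
14 | (S)-4-[7-hydroxy-6-(2-methylbut-3-en-2-yl)chroman-2-yl]-3,6-bis(3-methylbut-2-en-1-yl)benzene-1,2-diol (CNP0118330.1) | C=CC(C)(C)c1cc2c(cc1O)O[C@H](c1cc(CC=C(C)C)c(O)c(O)c1CC=C(C)C)CC2 | target

**Step count.** Total: 8 steps. Longest linear sequence: 7 steps (1, 2, 3, 5, 6, 7, 8).

**Steps most likely to fail**

Step 7 (nitrogen deletion). The amination at nitrogen may stall, the 1,1-diazene may be diverted before it loses nitrogen (dimerisation to a tetrazene, 1,2-hydrogen shift to a hydrazone), or the biradical may fragment by β-scission of the C2–O1 bond instead of recombining. The fallback sets out from aldehyde 2, uses bromo aldehyde 6, and comes back to the route at 12; it gives up the contraction and closes the pyran ring directly. Addition of MeMgBr to 2 should give the carbinol 1-{3,4-bis[(2-methylbut-3-en-2-yl)oxy]phenyl}ethan-1-ol F1, and MnO2 oxidation the acetophenone 1-{3,4-bis[(2-methylbut-3-en-2-yl)oxy]phenyl}ethan-1-one F2. Claisen–Schmidt condensation of F2 with 6 (KOH, EtOH) should give the (E)-chalcone F3, and conjugate reduction with [(Ph3P)CuH]6 the dihydrochalcone F4. Ru–(S,S)-TsDPEN transfer hydrogenation (HCO2H/Et3N) should then give the (S)-alcohol F5. Copper-catalysed intramolecular O-arylation under the conditions of step 6 closes the six-membered ring with retention to give 12.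

Step 8 (triple Claisen rearrangement). At 195 °C the first-formed ortho-(1,1-dimethylallyl)phenol may react on (abnormal Claisen rearrangement, cyclisation to a coumaran) and the free catechol may degrade before the last rearrangement is complete. The fallback sets out from 12 and comes back at 14. The rearrangement is run in PhNEt2 with Ac2O and NaOAc, so that the phenols 13 and 14 are acetylated as they form and are shielded from the onward reactions, to give the triacetate of the target F6. Mild methanolysis (K2CO3, MeOH, rt) then releases 14.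

Step 6 (copper-catalysed ring closure). C–O coupling at the unactivated aryl bromide may be too slow at a temperature that the tertiary allyl aryl ethers survive, so that premature Claisen rearrangement or oxidation of the amine competes. The fallback sets out from amino alcohol 4 and comes back at 9. Commercial methyl 2-fluoro-4-hydroxybenzoate is O-prenylated (prenyl bromide, K2CO3) to methyl 2-fluoro-4-[(3-methylbut-2-en-1-yl)oxy]benzoate F7. The sodium alkoxide of 4 (NaH, DMF, 0 to 60 °C) displaces the fluoride ortho to the ester by SNAr, with retention at the carbinol carbon, and the amine closes the lactam to give the benzoxazepin-5-one F8. LiAlH4 in THF reduces the lactam to 9.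

**Further compounds**

F1 | step 7 | 1-{3,4-bis[(2-methylbut-3-en-2-yl)oxy]phenyl}ethan-1-ol (racemic) | CC(O)c1ccc(OC(C)(C)C=C)c(OC(C)(C)C=C)c1
F2 | step 7 | 1-{3,4-bis[(2-methylbut-3-en-2-yl)oxy]phenyl}ethan-1-one | CC(=O)c1ccc(OC(C)(C)C=C)c(OC(C)(C)C=C)c1
F3 | step 7 | (E)-1-{3,4-bis[(2-methylbut-3-en-2-yl)oxy]phenyl}-3-{2-bromo-4-[(3-methylbut-2-en-1-yl)oxy]phenyl}prop-2-en-1-one | O=C(/C=C/c1ccc(OCC=C(C)C)cc1Br)c1ccc(OC(C)(C)C=C)c(OC(C)(C)C=C)c1
F4 | step 7 | 1-{3,4-bis[(2-methylbut-3-en-2-yl)oxy]phenyl}-3-{2-bromo-4-[(3-methylbut-2-en-1-yl)oxy]phenyl}propan-1-one | O=C(CCc1ccc(OCC=C(C)C)cc1Br)c1ccc(OC(C)(C)C=C)c(OC(C)(C)C=C)c1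
F5 | step 7 | (S)-1-{3,4-bis[(2-methylbut-3-en-2-yl)oxy]phenyl}-3-{2-bromo-4-[(3-methylbut-2-en-1-yl)oxy]phenyl}propan-1-ol | O[C@@H](CCc1ccc(OCC=C(C)C)cc1Br)c1ccc(OC(C)(C)C=C)c(OC(C)(C)C=C)c1
F6 | step 8 | (S)-4-[7-acetoxy-6-(2-methylbut-3-en-2-yl)chroman-2-yl]-3,6-bis(3-methylbut-2-en-1-yl)-1,2-phenylene diacetate | C=CC(C)(C)c1cc2c(cc1OC(C)=O)O[C@H](c1cc(CC=C(C)C)c(OC(C)=O)c(OC(C)=O)c1CC=C(C)C)CC2
F7 | step 6 | methyl 2-fluoro-4-[(3-methylbut-2-en-1-yl)oxy]benzoate | COC(=O)c1ccc(OCC=C(C)C)cc1F
F8 | step 6 | (R)-2-{3,4-bis[(2-methylbut-3-en-2-yl)oxy]phenyl}-8-[(3-methylbut-2-en-1-yl)oxy]-3,4-dihydro-1,4-benzoxazepin-5(2H)-one | O=C1NC[C@@H](c2ccc(OC(C)(C)C=C)c(OC(C)(C)C=C)c2)Oc2cc(OCC=C(C)C)ccc21
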